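I decide to reckon the new flask with one number from the ochre run, and to read the whole flask as a ladder against it.

| setting | ochre | flask |
|---|---|---|
| starting material | 0.10 M | 0.067 M |
| partner | 0.0737 M | 0.0737 M |
| remark | run made earlier |  |
| time |  | 15 d |

ochre run (percent of the starting material charged)

| time / d | isomer of the product A / % | target / % |
|---|---|---|
| 0.417 | 1.7 | 32.3 |
| 0.833 | 2.8 | 34.7 |
| 1.25 | 2.0 | 33.0 |
| 1.67 | 2.7 | 31.2 |
| 2.00 | 2.6 | 29.9 |
| 2.50 | 2.8 | 27.4 |
| 3.00 | 2.3 | 26.6 |

(readings scatter by 0.3 percentage points)



- share of isomer of the product A in isomer of the product A plus target at 12 min
- share of isomer of the product A in isomer of the product A plus target at 8.0 h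
- share of isomer of the product A in isomer of the product A plus target at 15 d

1. Formation comes first. In the ochre run, target stands at 32.3 % at the first reading and has its highest reading, 34.7 %, at 0.833 d. Both 12 min and 8.0 h lie before the first reading.

2. Then target falls. The drain half-life, the time in which target halves on the falling part of its curve, follows from the fall in the ochre run to 26.6 % at 3.00 d: 5.65 d.

3. I replace the first 3 readings by their mean, which gives an early share of 6.10 %, my reading of the selectivity under kinetic control. This mean reaches out to 1.25 d, later than 12 min and 8.0 h, and the first reading alone gives 5.00 %, so my figure may stand high for those early times. I assume that both products form from the same pair, so the new flask's lower c(starting material) leaves this share alone. I use the same rough figure at 12 min and at 8.0 h.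

4. At 15 d the new flask has passed 2.51 drain half-lives. The isomer of the product A stays between 1.7 % and 2.8 % in the ochre run, so I hold it flat. Its odds against target then grow by 5.70, and my share is 27.0 %.

The forecast gives 5 %, 5.8 % and 24 %, “assuming the lower starting-material concentration changes selectivity little”. It stands below my figures at all 3 times.

The new flask gives 4.34 %, 4.82 % and 24.4 %, each within the forecast's margin.

    partner → decomposed reagent (k = 0.0359 /h)
    target ⇌ isomer of the product B (K = 0.540, k = 0.0157 /h)
    starting material + partner ⇌ isomer of the product A (K = 1520 /M, k = 0.0516 /M/h)
    starting material + partner ⇌ target (K = 120 /M, k = 1.14 /M/h)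

At 15.0 d the new flask makes target at 0.374 of the rate at which it uses it up. The isomer of the product A has a half-life of 850 d for going back, long against the run. Against the 2.51 drain half-lives of 5.65 d, target in the new flask goes from 38.3 % at 1.50 d to 14.7 % at 15.0 d, while the isomer of the product A goes from 2.86 % to 4.73 %. For the neighbour flask with c(starting material) = 0.017 M, the same drain gives the same 27.0 %, and that flask ends at 29.9 %.

The runs were computed for substances that don't exist, and the scatter is random.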